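The readings come from a simulation on assumed constants.

At 80 min you want the target in the north-east flask, and your hunch is that the bigger charge simply takes longer than the south-west run.

| flask | solid substrate | precatalyst | remark | time |
|---|---|---|---|---|
| north-east | 0.050 M | 10 µM | the very flask that is asked about, followed so far |  |
| south-west | 0.034 M | 10 µM | run made earlier |  |
| flask | 0.050 M | 10 µM |  | 80 min |

| run | time / min | target / % | solid substrate / % |
|---|---|---|---|
| north-east | 4.00 | 0.9 | 75.8 |
| north-east | 8.00 | 0 | 68.3 |
| north-east | 12.0 | 3.1 | 66.5 |
| north-east | 15.0 | 4.0 | 65.5 |
| south-west | 6.00 | 0.3 | 58.1 |
| south-west | 15.0 | 4.8 | 47.1 |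
| south-west | 30.0 | 19.0 | 38.3 |
| south-west | 80.0 | 92.9 | 0.7 |

(scatter of a reading: 1 percentage point)

- given per volume of solution although it is solid: solid substrate
- what was read earlier has a scatter of 1 percentage point, one standard deviation
- at the start none of the solid substrate is in solution

- the target standing at 80 min, as a percentage of the solid substrate charged
- the change that raises the amount of target at 80 min, in percent of the solid substrate charged most ("none" if none brings more than 2 percentage points) (theta / epsilon / eta / none)
- amount of target at 80 min, in percent of the solid substrate charged, after epsilon

- theta: doubling the solubility of the solid substrate, all else as stated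
- epsilon: doubling the amount of precatalyst, all else as stated
- eta: doubling the dissolution coefficient of the solid substrate, all else as stated

Charged minus solid minus target in the south-west run at 15.0 min leaves 0.0164 M dissolved, which we take as saturation, and going on to 30.0 min multiplies the target by 3.96, the mark of an induction period. So we carry 47.7 min, the clock time: the time at which [target], growing as the square of the time while solid remains at this loading of precatalyst, reaches the saturation concentration. A first round for the north-east flask gives 91.9% at 80 min, but solid ends when target plus dissolved reaches the charge, at 68.5 min against 49.6 min south-west, which is earlier than the reading. Going round again, with the rate falling in step with the dissolved substrate after that time, leaves 0.00771 M dissolved, so we say 84.6%.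

The forecast says 85% (77% to 91%) and names epsilon as the change that brings most, reaching 98% (88% to 100%), with the effect of the loading untested, “since both runs used the same loading”; it reads the same runs as we do, so the match with our figure checks nothing.

The simulation gives 74.5% for the flask, and epsilon as the change that brings most, worth 25 percentage points and reaching 99.7%, on this scheme:

    starting material + enzyme → target + enzyme, rate k1*[starting material]*[enzyme]/(1 + ([starting material]/Km1)) (13.0 mM, k = 15000 M⁻¹ min⁻¹)
    solid substrate ⇌ starting material, rate k2*(cs2 - [starting material]) while solid is left; crystals form when [starting material] > cs2 (solubility = 16.0 mM, k = 0.380 min⁻¹)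
    precatalyst → enzyme (k = 0.0170 min⁻¹)

At 80.0 min the flask holds 74.3% of its catalyst as enzyme, with solid substrate at 0% and starting material at 25.5% of the charge. The clock time of 47.7 min gives 23.0% at 40.0 min, where the flask stands at 22.9%, and 91.9% at 80 min, where it stands at 74.5%. Scaled to a quarter for the neighbour charged with 2.5 × 10⁻⁶ M of precatalyst, it gives 23.0% at 80.0 min, and that neighbour, with solid substrate still at 49.7%, holds 19.3%.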